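## Analysis of the target

The target 28 is a polyprenylated acylphloroglucinol built on a bicyclo[3.3.1]nonane. C1 and C5 are the bridgeheads, C2–C3–C4 is the enolised β-diketone bridge with the 3,4-dihydroxybenzoyl group on C3, C9 is the bridging ketone, C6 a methylene, C7 a methine and C8 the gem-dimethyl carbon; ring A is C1, C8, C7, C6, C5, C9 and ring B is C1 to C5 with C9. C1 and C5 are quaternary and carry prenyl groups, C1 is also bonded to the quaternary C8, and C7 carries the (E)-geranyl chain. There are three stereocentres, (1S,5S,7S) for the drawn tautomer. C1 and C5 are tied to each other because the C2–C4 bridge can span ring A on one face only, so the free elements are the absolute configuration of one bridgehead and the orientation at C7, where geranyl is endo (on the face of ring A turned toward the C2–C4 bridge) and hydrogen is exo. Sensitive groups are the catechol (oxidised in base and air), the acidic triketone enol (closes onto the prenyl alkenes under acid, is O-alkylated easily) and three trisubstituted alkenes, which exclude hydrogenation and strong acids. The hard points are the adjacent quaternary carbons C1 and C8, the fully substituted bridgeheads and the endo group on C7, which must be placed under kinetic control. The strategy rests on C6: it is a methylene between C5, an enolisable carbon once ring B is a dearomatised phloroglucinol, and C7, so a C6=C7 double bond with an electron-withdrawing group on C7 makes C6 the β-carbon of an acceptor that C5 can reach, and that group can later be replaced by hydrogen from the open exo face.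

## Retrosynthetic reasoning

**O–Si bonds (28 from 27).** The catechol is masked to the end as its bis(triisopropylsilyl) ether 27. Aryl triisopropylsilyl ethers survive dilute acid, amide bases and dissolving metal, and fall to buffered fluoride, which touches neither the alkenes nor the enol.

**C7–H bond (27 from 26).** The hydrogen on C7 is put in last, by reductive removal of a phenylsulfonyl group from the geranylated sulfone 26. The forward step must deliver hydrogen to C7 from the exo face, the only open one, because the C2–C4 bridge lies under the endo face; this places geranyl endo. Cutting here keeps the least stable stereochemical feature out of every basic or hot step.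

**C7–C1′ bond (26 from 23 and 24).** The geranyl chain is attached by alkylating the α-sulfonyl carbanion of the bicyclic sulfone 23 with geranyl bromide 24. The sulfone that activated the ring closure is used a second time as the carbanion-stabilising group, so no extra functional group is needed on C7.

**C5–C6 bond (23 from 21).** Ring A is opened between C5 and C6. This is the only ring A bond whose cleavage leaves an aromatic-derived ring B intact and a terminal, unhindered acceptor carbon. The precursor 21 is a dearomatised aroylphloroglucinol whose quaternary C1 carries prenyl and a 2-methyl-3-(phenylsulfonyl)but-3-en-2-yl group. Forward, the C5 enolate carbon must add to C6 (not an enolate oxygen, not C3), and C1 must control C5.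

**Enantiomers, then C1–C8 (21 from 20, 20 from 19).** 21 has a single stereocentre and is obtained from the racemate 20 by chromatography on a chiral phase, the simplest dependable source of one enantiomer for a compound with no nearby handle for asymmetric induction. The C1–C8 bond between two quaternary carbons is cut by a retro-Claisen step to the aryl allyl ether 19. A [3,3] shift is the one reaction type that forms such a bond without an intermolecular attack on a tertiary carbon, and both ortho carbons of 19 carry prenyl, so either gives the same constitution.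

**O–CH2 bond (19 from 11 and 18).** The ether is made from the diprenylated triol 11 and the allylic bromide 18 at the hydroxyl para to the aroyl group, the most acidic and the only non-chelated one.

**Side chain (18 from 17, 17 from 15, 15 from 12 and 13).** The bromide comes from the tertiary allylic alcohol 17 by allylic transposition. 17 comes from the diol 15 by elimination across the primary carbinol, and 15 from 2-(phenylsulfonyl)ethanol 12 and acetone 13. This puts sulfur on the central carbon and the two methyls on the terminus with no regiochemical choice.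

**Two C–prenyl bonds (11 from 8 and 9).** The prenyl groups go onto the two free ring carbons of the acylphloroglucinol 8 with prenyl bromide 9, the standard C-alkylation of this class.

**Diaryl ketone (8 from 7, 7 from 6, 6 from 4 and 2; 4 from 3; 2 from 1).** A Friedel–Crafts acylation would not tolerate silyl ethers, so the ketone is cut at the aryl–carbonyl bond. The aryllithium of tris(methoxymethyl) phloroglucinol 4 (from phloroglucinol 3) adds to the silylated aldehyde 2 (from 3,4-dihydroxybenzaldehyde 1). Oxidation of carbinol 6 gives ketone 7, and acid removes the acetals to give 8 with the silyl ethers intact.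

## Alternatives that were turned down

**Alternative 1:** The C1–C2 bond is cut. The precursor is the fused enol lactone A2, in which O9 of a ring A enol (C1=C9) is acylated by C2 of a 3-methoxyacryloyl unit attached to C5. Irradiation near 300 nm would cleave O9–C2, and the acyl radical would recombine at C1 (a photo-Fries-type 1,3-acyl shift), giving the C3-unsubstituted methyl enol ether A1.
- For it: the crowded C1–C2 bond is made inside a radical pair without acid or base, the ring B oxygens come out differentiated, and C5 and C7 are set early on a monocyclic ketone where asymmetric catalysis applies. No resolution is needed, and on that point it is stronger than the chosen route.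
- Against it: A2 needs ring A with C5, C7 and C8 in place and a regiodefined tetrasubstituted enol ester. Recombination must occur at a carbon flanked by two quaternary centres, while return to oxygen, decarbonylation and ketene formation compete. The three trisubstituted alkenes and the chromophore of A1 are exposed to the same light. C3 must still be aroylated and the enol ether cleaved afterwards.
- Comparison: the chosen route carries the aroyl group from the start, needs three steps after ring closure and closes the ring by a ground-state ionic reaction of a known class. It gives up the early, catalyst-controlled stereochemistry of A2.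

**Alternative 2:** The C3–C4 bond is cut. The precursor A4 is a ring A cyclohexanone with a formyl group (C4) on C5 and a diazoacetyl group (C2, C3) on C1, cis to each other. A divalent tin Lewis acid would activate the aldehyde, the diazo carbon would add, and a 1,2-hydride shift with loss of dinitrogen would give the β-diketone A3 (intramolecular Roskamp homologation).
- For it: the closure is mild and gives ring B directly at the diketone oxidation level with C3 free, so C3 aroylation is easy and no enol ether has to be cleaved. C7 is again fixed early.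
- Against it: A4 needs two quaternary centres α and α′ to the ketone with both carbon substituents on the same face, plus C7. The β-keto aldehyde on C5 is prone to deformylation. The diazoketone has to be built on a neopentyl-type carbon next to C8. The activated aldehyde sits three atoms from the C5 prenyl alkene (carbonyl-ene or Prins closure), and epoxide formation or carbon migration compete with the hydride shift.
- Comparison: once A4 exists the closure is probably as dependable as the chosen one. The way to A4 is much longer than the eight linear steps from 3 to the racemic precursor 20. The chosen route pays with a resolution and a late C7.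

**Alternative 3:** The C4–C5 bond is cut. The precursor A6 is the ring A silyl enol ether (C5=C9) carrying an ethoxy-ynone (C2, C3, C4) on C1. A cationic phosphine complex of monovalent gold would activate the alkyne, C5 would add to C4 in a 6-endo-dig closure, and an added alcohol would take gold from C3 and silicon from O9, giving the ethyl enol ether A5.
- For it: gold-catalysed closure of silyl enol ethers onto alkynes is an established, very mild way to bridged ketones, and the enol ether regiochemistry is fixed because C1 is quaternary. For the ring-forming event itself this alternative has the closest precedent and is at least as strong as the chosen step.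
- Against it: the C1 prenyl alkene and the ynone form a 1,6-enyne, which gold can cycloisomerise. The ynol ether is easily hydrated. A6 needs C1, C7 and C8 set on a cyclohexanone beforehand, with the ynone installed next to the gem-dimethyl carbon. After closure, C3 aroylation and removal of the ethyl group remain.
- Comparison: the chosen strategy builds ring B from phloroglucinol in a few aromatic steps and has the aroyl group in place. It accepts a less precedented acceptor (a sulfone with a quaternary C8) in exchange for the shorter route.

Key step: step 13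

Assumption: the enolised triketone is drawn throughout as the tautomer with the C2 carbonyl and the C4 enol, and CIP descriptors refer to that tautomer and to the numbering above. Where C7 carries the sulfone (23, 26), the epimer expected is drawn, and the other epimer would serve equally.

## Route

Step 1
Reactants: 1 3,4-dihydroxybenzaldehyde
Product: 2 3,4-bis(triisopropylsilyloxy)benzaldehyde
Conditions: i-Pr3SiCl, imidazole, DMF, 25 → 40 °C
Reagents that add atoms: triisopropylsilyl chloride, CC(C)[Si](Cl)(C(C)C)C(C)C
Why: Standard silylation of both phenols; the aldehyde is untouched. Triisopropylsilyl is chosen because its aryl ethers should survive the acid of step 5 and the bases of steps 6 to 14 yet fall to fluoride in step 16.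

Step 2
Reactants: 3 phloroglucinol
Product: 4 1,3,5-tris(methoxymethoxy)benzene
Conditions: NaH, MeOCH2Cl, DMF, 0 °C → rt
Reagents that add atoms: chloromethyl methyl ether, COCCl
Why: Williamson-type O-alkylation with a hard chloromethyl ether should give the tris-acetal. The acetals direct the lithiation of step 3 and are removed by acid that the silyl ethers tolerate.

Step 3
Reactants: 4 1,3,5-tris(methoxymethoxy)benzene; 2 3,4-bis(triisopropylsilyloxy)benzaldehyde
Product: 6 [3,4-bis(triisopropylsilyloxy)phenyl][2,4,6-tris(methoxymethoxy)phenyl]methanol (racemic), via 2,4,6-tris(methoxymethoxy)phenyllithium 5 (not isolated)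
Conditions: n-BuLi, THF, 0 °C; then 2, −78 °C → rt; aq. NH4Cl
Reagents that add atoms: none
Why: Directed ortho-metalation between two acetal oxygens (the three ring positions are equivalent), then 1,2-addition of the aryllithium to the aldehyde. The carbinol stereocentre is removed in step 4.

Step 4
Reactants: 6 [3,4-bis(triisopropylsilyloxy)phenyl][2,4,6-tris(methoxymethoxy)phenyl]methanol
Product: 7 [3,4-bis(triisopropylsilyloxy)phenyl][2,4,6-tris(methoxymethoxy)phenyl]methanone
Conditions: Dess–Martin periodinane, NaHCO3, CH2Cl2, rt
Reagents that add atoms: none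
Why: Dess–Martin oxidation of a diarylmethanol under buffered, neutral conditions that leave acetals and silyl ethers alone.

Step 5
Reactants: 7 [3,4-bis(triisopropylsilyloxy)phenyl][2,4,6-tris(methoxymethoxy)phenyl]methanone
Product: 8 [3,4-bis(triisopropylsilyloxy)phenyl](2,4,6-trihydroxyphenyl)methanone
Conditions: aq. HCl (3 M), MeOH/THF, 45 °C
Reagents that add atoms: none
Why: Acid-catalysed acetal exchange with methanol removes the three methoxymethyl groups, which are activated by the ortho/para acyl group. Aryl triisopropylsilyl ethers are slow to cleave in dilute methanolic acid.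

Step 6
Reactants: 8 [3,4-bis(triisopropylsilyloxy)phenyl](2,4,6-trihydroxyphenyl)methanone; 9 prenyl bromide (1-bromo-3-methylbut-2-ene)
Product: 11 [3,4-bis(triisopropylsilyloxy)phenyl][2,4,6-trihydroxy-3,5-bis(3-methylbut-2-enyl)phenyl]methanone, via 3-prenyl ketone 10 (not isolated)
Conditions: 9 (2.2 equiv), DBU (2.2 equiv), THF, 0 °C → rt
Reagents that add atoms: none
Why: C-prenylation of an acylphloroglucinol at its two free ring carbons, the usual outcome with allylic bromides. A non-hydroxylic amidine base spares the silyl ethers; O-prenyl and triprenyl by-products are expected and removed by chromatography.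

Step 7
Reactants: 12 2-(phenylsulfonyl)ethanol; 13 acetone
Product: 15 3-methyl-2-(phenylsulfonyl)butane-1,3-diol (racemic), via dilithio sulfone 14 (not isolated)
Conditions: n-BuLi (2.1 equiv), THF, −78 → −30 °C; then 13, −78 °C; aq. NH4Cl
Reagents that add atoms: none
Why: The O,C-dianion of a β-hydroxy sulfone adds through carbon to the ketone (aldol-type addition of a sulfonyl carbanion). The β-oxido group cannot leave, so no vinyl sulfone forms.

Step 8
Reactants: 15 3-methyl-2-(phenylsulfonyl)butane-1,3-diol
Product: 17 2-methyl-3-(phenylsulfonyl)but-3-en-2-ol, via primary mesylate 16 (not isolated)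
Conditions: MeSO2Cl (1.1 equiv), Et3N (2.5 equiv), CH2Cl2, 0 °C → rt
Reagents that add atoms: none
Why: Only the primary hydroxyl is sulfonylated; E1cB elimination through the acidic α-sulfonyl hydrogen then gives the 2-sulfonyl allylic alcohol, the formal Baylis–Hillman adduct of phenyl vinyl sulfone and acetone.

Step 9
Reactants: 17 2-methyl-3-(phenylsulfonyl)but-3-en-2-ol
Product: 18 1-bromo-3-methyl-2-(phenylsulfonyl)but-2-ene
Conditions: PBr3 (0.4 equiv), Et2O, 0 °C → rt
Reagents that add atoms: phosphorus tribromide, BrP(Br)Br
Why: SN2′ bromination with allylic transposition, the standard conversion of tertiary Baylis–Hillman-type alcohols into 2-(bromomethyl) alkenes. Bromide adds to the terminal methylene and the activated tertiary oxygen leaves; the sulfone disfavours an SN1 path.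

Step 10
Reactants: 11 [3,4-bis(triisopropylsilyloxy)phenyl][2,4,6-trihydroxy-3,5-bis(3-methylbut-2-enyl)phenyl]methanone; 18 1-bromo-3-methyl-2-(phenylsulfonyl)but-2-ene
Product: 19 [3,4-bis(triisopropylsilyloxy)phenyl]{2,6-dihydroxy-3,5-bis(3-methylbut-2-enyl)-4-[3-methyl-2-(phenylsulfonyl)but-2-enyloxy]phenyl}methanone
Conditions: K2CO3 (1.1 equiv), acetone, rt
Reagents that add atoms: none
Why: Williamson ether synthesis at the hydroxyl para to the aroyl group, the most acidic one and the only one not hydrogen-bonded to the ketone. A weak carbonate base in acetone favours O- over C-alkylation and cannot deconjugate the vinyl sulfone.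

Step 11
Reactants: 19 [3,4-bis(triisopropylsilyloxy)phenyl]{2,6-dihydroxy-3,5-bis(3-methylbut-2-enyl)-4-[3-methyl-2-(phenylsulfonyl)but-2-enyloxy]phenyl}methanone
Product: 20 racemic 2-[3,4-bis(triisopropylsilyloxy)benzoyl]-3,5-dihydroxy-4,6-bis(3-methylbut-2-enyl)-6-[2-methyl-3-(phenylsulfonyl)but-3-en-2-yl]cyclohexa-2,4-dien-1-one
Conditions: PhMe, 110 °C, sealed tube, Ar
Reagents that add atoms: none
Why: Aromatic Claisen rearrangement to a prenyl-bearing ortho carbon forms C1–C8; the two faces of each ortho carbon are enantiotopic, so the product is racemic. It cannot re-aromatise and should be held as the enolised triketone, as lupulone-type compounds are; the sulfone on the central allyl carbon suppresses ionisation of the ether.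

Step 12
Reactants: 20 racemic 2-[3,4-bis(triisopropylsilyloxy)benzoyl]-3,5-dihydroxy-4,6-bis(3-methylbut-2-enyl)-6-[2-methyl-3-(phenylsulfonyl)but-3-en-2-yl]cyclohexa-2,4-dien-1-one
Product: 21 (6S)-2-[3,4-bis(triisopropylsilyloxy)benzoyl]-3,5-dihydroxy-4,6-bis(3-methylbut-2-enyl)-6-[2-methyl-3-(phenylsulfonyl)but-3-en-2-yl]cyclohexa-2,4-dien-1-one
Conditions: preparative HPLC on amylose tris(3,5-dimethylphenylcarbamate), hexane/i-PrOH/CF3CO2H
Reagents that add atoms: none
Why: Separation of enantiomers on a chiral stationary phase; the acid modifier keeps the vinylogous acid protonated. The fraction with (S) at the quaternary carbon (C1 of the later bicycle) should be identified by anomalous-dispersion X-ray analysis of crystalline 23.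

Step 13
Reactants: 21 (6S)-2-[3,4-bis(triisopropylsilyloxy)benzoyl]-3,5-dihydroxy-4,6-bis(3-methylbut-2-enyl)-6-[2-methyl-3-(phenylsulfonyl)but-3-en-2-yl]cyclohexa-2,4-dien-1-one
Product: 23 (1S,5S,7R)-3-[3,4-bis(triisopropylsilyloxy)benzoyl]-4-hydroxy-8,8-dimethyl-1,5-bis(3-methylbut-2-enyl)-7-(phenylsulfonyl)bicyclo[3.3.1]non-3-ene-2,9-dione, via dipotassium dienolate 22 (not isolated)
Conditions: KN(SiMe3)2 (2.5 equiv), THF, 0 → 65 °C; then aq. HCl (1 M), 0 °C
Reagents that add atoms: none
Why: Two equivalents of base convert the vinylogous diacid 21 into the dienolate 22, whose C5 carbon adds to the unsubstituted terminus C6 of the tethered vinyl sulfone; the α-sulfonyl carbanion left on C7 is protonated by the hexamethyldisilazane formed in the deprotonation or on work-up, and this proton transfer, with the triketone enolate kept, should make the carbon adduct the sink. The closest known reaction type is the Michael closure of dearomatised acylphloroglucinol enolates onto α-substituted acrylate and enal acceptors in alkylative dearomatisation–annulation; here the acceptor is a sulfone and C8 is quaternary. Ring A (C5, C6, C7, C8, C1, C9) closes in a 6-endo-trig mode, both alkene carbons ending in the new ring. C5 is controlled by C1: the tether C8–C7–C6 can reach C5 only on the face of the flat ring B on which C8 stands, so (1S) dictates (5S). C7 is formed by protonation and is expected to settle under the excess base as the exo sulfone (7R); its configuration does not matter because the centre is rebuilt in steps 14 and 15. The step needs attack through C5 and not through O9, O2 or C3: oxygen closure gives a β-oxy sulfone carbanion that expels the enolate again, so it is reversible, and C3 is the least nucleophilic enolate carbon, carries the aroyl group and would give a non-enolisable triketone that can also revert. The gem-dimethyl group on C8 favours the folded conformer, the acceptor terminus is unhindered, and C8 has no hydrogen through which the vinyl sulfone could isomerise.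

Step 14
Reactants: 23 (1S,5S,7R)-3-[3,4-bis(triisopropylsilyloxy)benzoyl]-4-hydroxy-8,8-dimethyl-1,5-bis(3-methylbut-2-enyl)-7-(phenylsulfonyl)bicyclo[3.3.1]non-3-ene-2,9-dione; 24 geranyl bromide ((2E)-1-bromo-3,7-dimethylocta-2,6-diene)
Product: 26 (1S,5S,7S)-3-[3,4-bis(triisopropylsilyloxy)benzoyl]-7-[(2E)-3,7-dimethylocta-2,6-dienyl]-4-hydroxy-8,8-dimethyl-1,5-bis(3-methylbut-2-enyl)-7-(phenylsulfonyl)bicyclo[3.3.1]non-3-ene-2,9-dione, via dilithio sulfone 25 (not isolated)
Conditions: LiN(i-Pr)2 (2.3 equiv), THF/DMPU, −78 → −40 °C; then 24 (1.5 equiv), −78 → 0 °C; aq. NH4Cl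
Reagents that add atoms: none
Why: Dianion alkylation: the first equivalent of base makes the triketone enolate, which also shields the carbonyl groups, and the second makes the α-sulfonyl carbanion, which is far more nucleophilic and should take the primary allylic bromide by SN2 with the (E)-alkene intact. Attack from the exo face is expected (geranyl exo, sulfonyl endo), but the C7 configuration is erased in step 15.

Step 15
Reactants: 26 (1S,5S,7S)-3-[3,4-bis(triisopropylsilyloxy)benzoyl]-7-[(2E)-3,7-dimethylocta-2,6-dienyl]-4-hydroxy-8,8-dimethyl-1,5-bis(3-methylbut-2-enyl)-7-(phenylsulfonyl)bicyclo[3.3.1]non-3-ene-2,9-dione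
Product: 27 (1S,5S,7S)-3-[3,4-bis(triisopropylsilyloxy)benzoyl]-7-[(2E)-3,7-dimethylocta-2,6-dienyl]-4-hydroxy-8,8-dimethyl-1,5-bis(3-methylbut-2-enyl)bicyclo[3.3.1]non-3-ene-2,9-dione
Conditions: Na(Hg) (6% Na), Na2HPO4, MeOH/THF, −20 °C; then aq. NaH2PO4
Reagents that add atoms: none
Why: Reductive desulfonylation by electron transfer: the C–S bond breaks, sulfinate leaves, and the C7 carbanion is protonated by methanol. The endo face is covered by the C2–C4 bridge, whose enolate carries no proton under the buffer, so hydrogen should arrive on the exo face and leave geranyl endo (7S); the ionised triketone is also protected from reduction.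

Step 16
Reactants: 27 (1S,5S,7S)-3-[3,4-bis(triisopropylsilyloxy)benzoyl]-7-[(2E)-3,7-dimethylocta-2,6-dienyl]-4-hydroxy-8,8-dimethyl-1,5-bis(3-methylbut-2-enyl)bicyclo[3.3.1]non-3-ene-2,9-dione
Product: 28 (1S,5S,7S)-3-(3,4-dihydroxybenzoyl)-7-[(2E)-3,7-dimethylocta-2,6-dienyl]-4-hydroxy-8,8-dimethyl-1,5-bis(3-methylbut-2-enyl)bicyclo[3.3.1]non-3-ene-2,9-dione
Conditions: Bu4NF, AcOH, THF, 0 °C, Ar
Reagents that add atoms: none
Why: Fluoride cleavage of the two aryl silyl ethers. Acetic acid keeps the catechol and the enol protonated, which should prevent air oxidation and base-induced side reactions; no stereocentre is touched.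

## Compound list

1 | 3,4-dihydroxybenzaldehyde | O=Cc1ccc(O)c(O)c1 | starting material
2 | 3,4-bis(triisopropylsilyloxy)benzaldehyde | O=Cc1ccc(O[Si](C(C)C)(C(C)C)C(C)C)c(O[Si](C(C)C)(C(C)C)C(C)C)c1 | intermediate
3 | phloroglucinol | Oc1cc(O)cc(O)c1 | starting material
4 | 1,3,5-tris(methoxymethoxy)benzene | COCOc1cc(OCOC)cc(OCOC)c1 | intermediate
5 | 2,4,6-tris(methoxymethoxy)phenyllithium | [Li]c1c(OCOC)cc(OCOC)cc1OCOC | intermediate (not isolated)
6 | [3,4-bis(triisopropylsilyloxy)phenyl][2,4,6-tris(methoxymethoxy)phenyl]methanol, racemic | COCOc1cc(OCOC)c(C(O)c2ccc(O[Si](C(C)C)(C(C)C)C(C)C)c(O[Si](C(C)C)(C(C)C)C(C)C)c2)c(OCOC)c1 | intermediate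
7 | [3,4-bis(triisopropylsilyloxy)phenyl][2,4,6-tris(methoxymethoxy)phenyl]methanone | COCOc1cc(OCOC)c(C(=O)c2ccc(O[Si](C(C)C)(C(C)C)C(C)C)c(O[Si](C(C)C)(C(C)C)C(C)C)c2)c(OCOC)c1 | intermediate
8 | [3,4-bis(triisopropylsilyloxy)phenyl](2,4,6-trihydroxyphenyl)methanone | O=C(c1ccc(O[Si](C(C)C)(C(C)C)C(C)C)c(O[Si](C(C)C)(C(C)C)C(C)C)c1)c1c(O)cc(O)cc1O | intermediate
9 | prenyl bromide (1-bromo-3-methylbut-2-ene) | CC(C)=CCBr | starting material
10 | [3,4-bis(triisopropylsilyloxy)phenyl][2,4,6-trihydroxy-3-(3-methylbut-2-enyl)phenyl]methanone | CC(C)=CCc1c(O)cc(O)c(C(=O)c2ccc(O[Si](C(C)C)(C(C)C)C(C)C)c(O[Si](C(C)C)(C(C)C)C(C)C)c2)c1O | intermediate (not isolated)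
11 | [3,4-bis(triisopropylsilyloxy)phenyl][2,4,6-trihydroxy-3,5-bis(3-methylbut-2-enyl)phenyl]methanone | CC(C)=CCc1c(O)c(CC=C(C)C)c(O)c(C(=O)c2ccc(O[Si](C(C)C)(C(C)C)C(C)C)c(O[Si](C(C)C)(C(C)C)C(C)C)c2)c1O | intermediate
12 | 2-(phenylsulfonyl)ethanol | OCCS(=O)(=O)c1ccccc1 | starting material
13 | acetone | CC(C)=O | starting material
14 | O,C-dilithio derivative of 2-(phenylsulfonyl)ethanol | [Li]OCC([Li])S(=O)(=O)c1ccccc1 | intermediate (not isolated)
15 | 3-methyl-2-(phenylsulfonyl)butane-1,3-diol, racemic | CC(C)(O)C(CO)S(=O)(=O)c1ccccc1 | intermediate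
16 | 3-hydroxy-3-methyl-2-(phenylsulfonyl)butyl methanesulfonate | CC(C)(O)C(COS(C)(=O)=O)S(=O)(=O)c1ccccc1 | intermediate (not isolated)
17 | 2-methyl-3-(phenylsulfonyl)but-3-en-2-ol | C=C(C(C)(C)O)S(=O)(=O)c1ccccc1 | intermediate
18 | 1-bromo-3-methyl-2-(phenylsulfonyl)but-2-ene | CC(C)=C(CBr)S(=O)(=O)c1ccccc1 | intermediate
19 | [3,4-bis(triisopropylsilyloxy)phenyl]{2,6-dihydroxy-3,5-bis(3-methylbut-2-enyl)-4-[3-methyl-2-(phenylsulfonyl)but-2-enyloxy]phenyl}methanone | CC(C)=CCc1c(O)c(C(=O)c2ccc(O[Si](C(C)C)(C(C)C)C(C)C)c(O[Si](C(C)C)(C(C)C)C(C)C)c2)c(O)c(CC=C(C)C)c1OCC(=C(C)C)S(=O)(=O)c1ccccc1 | intermediate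
20 | racemic 2-[3,4-bis(triisopropylsilyloxy)benzoyl]-3,5-dihydroxy-4,6-bis(3-methylbut-2-enyl)-6-[2-methyl-3-(phenylsulfonyl)but-3-en-2-yl]cyclohexa-2,4-dien-1-one | C=C(S(=O)(=O)c1ccccc1)C(C)(C)C2(CC=C(C)C)C(=O)C(C(=O)c3ccc(O[Si](C(C)C)(C(C)C)C(C)C)c(O[Si](C(C)C)(C(C)C)C(C)C)c3)=C(O)C(CC=C(C)C)=C2O | intermediate
21 | (6S)-enantiomer of 20, the precursor of the key step | C=C(S(=O)(=O)c1ccccc1)C(C)(C)[C@]2(CC=C(C)C)C(=O)C(C(=O)c3ccc(O[Si](C(C)C)(C(C)C)C(C)C)c(O[Si](C(C)C)(C(C)C)C(C)C)c3)=C(O)C(CC=C(C)C)=C2O | intermediate
22 | dipotassium dienolate of 21 | C=C(S(=O)(=O)c1ccccc1)C(C)(C)[C@]2(CC=C(C)C)C(=O)C(C(=O)c3ccc(O[Si](C(C)C)(C(C)C)C(C)C)c(O[Si](C(C)C)(C(C)C)C(C)C)c3)=C([O-])C(CC=C(C)C)=C2[O-].[K+].[K+] | intermediate (not isolated)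
23 | (1S,5S,7R)-3-[3,4-bis(triisopropylsilyloxy)benzoyl]-4-hydroxy-8,8-dimethyl-1,5-bis(3-methylbut-2-enyl)-7-(phenylsulfonyl)bicyclo[3.3.1]non-3-ene-2,9-dione (sulfonyl exo) | O=S(=O)(c1ccccc1)[C@@H]1C[C@]2(CC=C(C)C)C(=O)[C@@](CC=C(C)C)(C(=O)C(C(=O)c3ccc(O[Si](C(C)C)(C(C)C)C(C)C)c(O[Si](C(C)C)(C(C)C)C(C)C)c3)=C2O)C1(C)C | intermediate
24 | geranyl bromide ((2E)-1-bromo-3,7-dimethylocta-2,6-diene) | CC(C)=CCC/C(C)=C/CBr | starting material
25 | dilithio derivative of 23 (C7 carbanion and triketone enolate) | O=S(=O)(c1ccccc1)[C-]1C[C@]2(CC=C(C)C)C(=O)[C@@](CC=C(C)C)(C(=O)C(C(=O)c3ccc(O[Si](C(C)C)(C(C)C)C(C)C)c(O[Si](C(C)C)(C(C)C)C(C)C)c3)=C2[O-])C1(C)C.[Li+].[Li+] | intermediate (not isolated)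
26 | (1S,5S,7S)-3-[3,4-bis(triisopropylsilyloxy)benzoyl]-7-[(2E)-3,7-dimethylocta-2,6-dienyl]-4-hydroxy-8,8-dimethyl-1,5-bis(3-methylbut-2-enyl)-7-(phenylsulfonyl)bicyclo[3.3.1]non-3-ene-2,9-dione (geranyl exo) | CC(C)=CCC/C(C)=C/C[C@]1(S(=O)(=O)c3ccccc3)C[C@]2(CC=C(C)C)C(=O)[C@@](CC=C(C)C)(C(=O)C(C(=O)c4ccc(O[Si](C(C)C)(C(C)C)C(C)C)c(O[Si](C(C)C)(C(C)C)C(C)C)c4)=C2O)C1(C)C | intermediate
27 | (1S,5S,7S)-3-[3,4-bis(triisopropylsilyloxy)benzoyl]-7-[(2E)-3,7-dimethylocta-2,6-dienyl]-4-hydroxy-8,8-dimethyl-1,5-bis(3-methylbut-2-enyl)bicyclo[3.3.1]non-3-ene-2,9-dione (geranyl endo) | CC(C)=CCC/C(C)=C/C[C@H]1C[C@]2(CC=C(C)C)C(=O)[C@@](CC=C(C)C)(C(=O)C(C(=O)c3ccc(O[Si](C(C)C)(C(C)C)C(C)C)c(O[Si](C(C)C)(C(C)C)C(C)C)c3)=C2O)C1(C)C | intermediate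
28 | (1S,5S,7S)-3-(3,4-dihydroxybenzoyl)-7-[(2E)-3,7-dimethylocta-2,6-dienyl]-4-hydroxy-8,8-dimethyl-1,5-bis(3-methylbut-2-enyl)bicyclo[3.3.1]non-3-ene-2,9-dione | CC(C)=CCC/C(C)=C/C[C@H]1C[C@]2(CC=C(C)C)C(=O)[C@@](CC=C(C)C)(C(=O)C(C(=O)c3ccc(O)c(O)c3)=C2O)C1(C)C | target

## Step count and risk

Total: 16 steps. Longest linear sequence: 12 steps (3 → 4 → 6 → 7 → 8 → 11 → 19 → 20 → 21 → 23 → 26 → 27 → 28; the branch from 1 is equally long, the side chain from 12 is 10).

**Step 13 (key step).** The most likely failure is an unfavourable or reversible addition: the dianion trades a highly stabilised dienolate for a sulfonyl carbanion, so starting material may be recovered, the oxygen-closed dihydropyran may be trapped on quench, or some closure may leak through C3. Fallback: from 21, form the dianion with KH in THF, so that no amine conjugate acid is present, let the closure equilibrate at 0 to 25 °C, then add geranyl bromide 24 at −78 °C. The C7 carbanion, much more nucleophilic than the dienolate, is then drained irreversibly by C-alkylation instead of by proton transfer. This joins the route at 26 and makes no compound outside the list (F0).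

**Step 11.** The risk is a second [3,3] shift: a Cope rearrangement through the C9=C5 enol would move the side chain from C1 to C5 as the linear 3-methyl-2-(phenylsulfonyl)but-2-enyl isomer, relieving the strain between C1 and C8. Return to the ether at higher temperature is the other loss. Fallback: from 19, heat at the lowest effective temperature (80 to 100 °C, PhMe) with Et3N, which is too weak to deconjugate the ether but turns the strongly acidic Claisen product into its ammonium enolate, so that the Michael closure of step 13 consumes it as it forms. This gives the racemic bicyclic sulfone F1, which is resolved on the same chiral phase and joins the route at 23.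

**Step 14.** Deprotonation may be slow because the remaining hydrogen of the exo sulfone lies on the endo face, and alkylation at a carbon flanked by the quaternary C8 may be slower than O-geranylation of the enolate or ortho-metalation of the phenylsulfonyl ring. Fallback, from 23:
- The carbanion is trapped with monomeric formaldehyde, the smallest electrophile, and the alkoxide is acetylated in the flask (Ac2O), giving the β-acetoxy sulfone F2. Any enol acetate on the triketone is cleaved on bicarbonate work-up.
- Julia-type reductive elimination with Na(Hg) in buffered MeOH gives the 7-methylene compound F3.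
- 9-Borabicyclo[3.3.1]nonane adds to the 1,1-disubstituted alkene from the exo face, in preference to the trisubstituted prenyl alkenes. This puts hydrogen on C7 exo and boron on the new endo methylene, giving the alkylborane F4.
- B-alkyl Suzuki–Miyaura coupling of F4 with (E)-1-iodo-2,6-dimethylhepta-1,5-diene F5 (PdCl2(dppf) as divalent palladium precatalyst, AsPh3, Cs2CO3, DMF/H2O) completes the geranyl chain with retention of the (E)-geometry. F5 would be made from 6-methylhept-5-en-1-yne by zirconium-catalysed carboalumination (AlMe3, (C5H5)2ZrCl2) and iodinolysis.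

This joins the route at 27 and also bypasses step 15.

**Step 15.** Three things can go wrong: loss of facial selectivity in the protonation at C7 (giving the epimer with exo geranyl), 5-exo cyclisation of the transient tertiary C7 radical onto a bridgehead prenyl group, and over-reduction of the C9 ketone. Fallback: from 26, change the way hydrogen reaches C7 from protonation of a carbanion to hydrogen-atom transfer to the radical. Homogeneous electron transfer with SmI2 in THF/HMPA in the presence of a bulky thiol should quench the C7 radical from the exo face before it is reduced further or cyclises. This joins the route at 27 and makes no compound outside the list (F0).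

## Further compounds

F0 | step 13 | none | none
F1 | step 11 | racemic 3-[3,4-bis(triisopropylsilyloxy)benzoyl]-4-hydroxy-8,8-dimethyl-1,5-bis(3-methylbut-2-enyl)-7-(phenylsulfonyl)bicyclo[3.3.1]non-3-ene-2,9-dione (racemate of 23; the 1S,5S,7R enantiomer is drawn) | O=S(=O)(c1ccccc1)[C@@H]1C[C@]2(CC=C(C)C)C(=O)[C@@](CC=C(C)C)(C(=O)C(C(=O)c3ccc(O[Si](C(C)C)(C(C)C)C(C)C)c(O[Si](C(C)C)(C(C)C)C(C)C)c3)=C2O)C1(C)C
F2 | step 14 | 7-(acetoxymethyl)-7-(phenylsulfonyl) derivative of the bicycle (1S,5S; acetoxymethyl exo expected, C7 epimer immaterial) | CC(=O)OC[C@]1(S(=O)(=O)c3ccccc3)C[C@]2(CC=C(C)C)C(=O)[C@@](CC=C(C)C)(C(=O)C(C(=O)c4ccc(O[Si](C(C)C)(C(C)C)C(C)C)c(O[Si](C(C)C)(C(C)C)C(C)C)c4)=C2O)C1(C)C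
F3 | step 14 | (1S,5S)-3-[3,4-bis(triisopropylsilyloxy)benzoyl]-4-hydroxy-8,8-dimethyl-7-methylidene-1,5-bis(3-methylbut-2-enyl)bicyclo[3.3.1]non-3-ene-2,9-dione | C=C1C[C@]2(CC=C(C)C)C(=O)[C@@](CC=C(C)C)(C(=O)C(C(=O)c3ccc(O[Si](C(C)C)(C(C)C)C(C)C)c(O[Si](C(C)C)(C(C)C)C(C)C)c3)=C2O)C1(C)C
F4 | step 14 | B-alkyl-9-borabicyclo[3.3.1]nonane adduct of F3 (boron on the endo methylene of C7, hydrogen on C7 exo; not isolated) | C1CC2CCCC(C1)B2C[C@H]3C[C@]4(CC=C(C)C)C(=O)[C@@](CC=C(C)C)(C(=O)C(C(=O)c5ccc(O[Si](C(C)C)(C(C)C)C(C)C)c(O[Si](C(C)C)(C(C)C)C(C)C)c5)=C4O)C3(C)C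
F5 | step 14 | (E)-1-iodo-2,6-dimethylhepta-1,5-diene | I/C=C(\C)CCC=C(C)C
F0 | step 15 | none | none
A1 | alternative 1 | C3-unsubstituted bicyclic trione as its C4 methyl enol ether (configuration of 28 at C1, C5, C7) | CC(C)=CCC/C(C)=C/C[C@H]1C[C@]2(CC=C(C)C)C(=O)[C@@](CC=C(C)C)(C(=O)C=C2OC)C1(C)C
A2 | alternative 1 | fused enol lactone: ring A enol (C1=C9) acylated on O9 by C2 of a 3-methoxyacryloyl unit attached to C5 | CC(C)=CCC/C(C)=C/C[C@H]1C[C@]2(CC=C(C)C)C(OC(=O)C=C2OC)=C(CC=C(C)C)C1(C)C
A3 | alternative 2 | C3-unsubstituted bicyclic 2,4,9-trione (configuration of 28 at C1, C5, C7) | CC(C)=CCC/C(C)=C/C[C@H]1C[C@]2(CC=C(C)C)C(=O)[C@@](CC=C(C)C)(C(=O)CC2=O)C1(C)C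
A4 | alternative 2 | ring A cyclohexanone with formyl on C5 and diazoacetyl on C1, cis | CC(C)=CCC/C(C)=C/C[C@H]1C[C@@](CC=C(C)C)(C=O)C(=O)[C@@](CC=C(C)C)(C(=O)C=[N+]=[N-])C1(C)C
A5 | alternative 3 | C3-unsubstituted bicyclic trione as its C4 ethyl enol ether (configuration of 28 at C1, C5, C7) | CC(C)=CCC/C(C)=C/C[C@H]1C[C@]2(CC=C(C)C)C(=O)[C@@](CC=C(C)C)(C(=O)C=C2OCC)C1(C)C
A6 | alternative 3 | ring A tert-butyldimethylsilyl enol ether (C5=C9) with a 3-ethoxypropynoyl group on C1 | CC(C)=CCC/C(C)=C/C[C@H]1CC(CC=C(C)C)=C(O[Si](C)(C)C(C)(C)C)[C@@](CC=C(C)C)(C(=O)C#COCC)C1(C)C
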